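**Retrosynthetic overview**
1. Feature used: the only stereocentre is C2 of the chroman-4-one (pyranone) ring. It is a hemiketal carbon bonded to O1, OH, C3H2 and the CH2 that carries the 4-hydroxy-2-pyrone. It epimerises by O1–C2 ring opening to an achiral 1-(2-hydroxyaryl)-1,3-diketone, so no kinetically set configuration could be carried through a synthesis.
2. Key disconnection: O1–C2, closed last and reversibly. Both enantiomers are funnelled into one by crystallisation of a diastereomeric salt formed at the acidic pyrone 4-OH, one CH2 away from C2 (dynamic, stereoconvergent).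
3. C3–C4: the terminal carbanion of the trianion of 6-acetonyl-4-hydroxy-2-pyrone attacks the acylal carbonyl of a 5-isopentyl resorcylate acetonide. Loss of acetone frees the C8a phenol.
4. Benzene ring: biomimetic C4a–C5 aldol aromatisation of an open-chain diketo-dioxinone (trimethyldioxinone + acetyl + 4-methylpentanoyl). Pyrone ring: bought as triacetic acid lactone and extended by C2.
5. Ring order: pyrone (purchased), benzene, pyranone (first racemic, then one enantiomer).

Key step: step 8

Assumption: the free hemiketal is taken to hold its configuration as a solid and for hours in cold, weakly acidic solution; which hand of the amine gives the less soluble salt with the (2R)-hemiketal cannot be predicted, so that hand is fixed in a first screen (both are commercial, with mirror-image salts of identical solubility) and C2 is to be assigned by X-ray against the amine stereocentre.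

**Step 1**
Reactants: 1 2,2,6-trimethyl-4H-1,3-dioxin-4-one; 2 acetyl chloride
Product: 4 2,2-dimethyl-6-(2-oxopropyl)-4H-1,3-dioxin-4-one, via lithium dienolate 3 (not isolated)
Conditions: LiHMDS (2 equiv), THF, −78 °C; then 2, −78 → −20 °C; 1 M HCl
Reagents that add atoms: none
Why: Vinylogous Claisen-type C-acylation, in which the dienolate reacts at its γ-carbon (the former 6-methyl group) and the second equivalent of base absorbs the more acidic product.

**Step 2**
Reactants: 5 4-methylpentanoyl chloride
Product: 6 N-methoxy-N,4-dimethylpentanamide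
Conditions: MeNH(OMe)·HCl, K2CO3, CH2Cl2/H2O, 0 °C → rt
Reagents that add atoms: N,O-dimethylhydroxylamine hydrochloride, CNOC.Cl
Why: Schotten–Baumann amidation gives the Weinreb amide that allows a clean single acylation in step 3.

**Step 3**
Reactants: 4 2,2-dimethyl-6-(2-oxopropyl)-4H-1,3-dioxin-4-one; 6 N-methoxy-N,4-dimethylpentanamide
Product: 8 2,2-dimethyl-6-(7-methyl-2,4-dioxooctyl)-4H-1,3-dioxin-4-one, via dilithio dianion 7 (not isolated)
Conditions: LDA (2.1 equiv), THF, −78 → −40 °C; then 6, −78 → −30 °C; cold 1 M HCl
Reagents that add atoms: none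
Why: Weinreb ketone synthesis on a 1,3-dicarbonyl-type dianion, in which the last-formed terminal carbanion is the reactive site and the chelated tetrahedral adduct prevents over-addition and proton exchange with the product.

**Step 4**
Reactants: 8 2,2-dimethyl-6-(7-methyl-2,4-dioxooctyl)-4H-1,3-dioxin-4-one
Product: 10 7-(tert-butyldimethylsilyloxy)-2,2-dimethyl-5-(3-methylbutyl)-4H-1,3-benzodioxin-4-one, via free 7-hydroxybenzodioxinone 9 (not isolated)
Conditions: Et3N, 4 Å MS, CH2Cl2, rt; then TBSCl, DMAP (cat.), 0 °C → rt
Reagents that add atoms: tert-butyldimethylsilyl chloride, CC(C)(C)[Si](C)(C)Cl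
Why: Biomimetic intramolecular aldol condensation and aromatisation, in which C5 of the dioxinone adds to the ketone next to the isopentyl group (the only six-membered carbocycle within reach while the dioxinone locks the other carbonyls), water is lost, and the 7-OH, which as a phenoxide would deactivate the carbonyl in step 6, is silylated in the same flask.

**Step 5**
Reactants: 11 4-hydroxy-6-methyl-2H-pyran-2-one (triacetic acid lactone); 12 N-methoxy-N-methylacetamide
Product: 14 4-hydroxy-6-(2-oxopropyl)-2H-pyran-2-one, via dilithio dianion 13 (not isolated)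
Conditions: LDA (2.2 equiv), THF–DMPU, −78 → −20 °C; then 12, −78 → 0 °C; 1 M HCl
Reagents that add atoms: none
Why: Weinreb ketone synthesis on the O,C-dianion of the pyrone, which reacts at the lateral CH2 carbanion and not at the oxygen or at C3.

**Step 6**
Reactants: 10 7-(tert-butyldimethylsilyloxy)-2,2-dimethyl-5-(3-methylbutyl)-4H-1,3-benzodioxin-4-one; 14 4-hydroxy-6-(2-oxopropyl)-2H-pyran-2-one
Product: 17 rac-7-(tert-butyldimethylsilyloxy)-2-hydroxy-2-[(4-hydroxy-2-oxo-2H-pyran-6-yl)methyl]-5-(3-methylbutyl)chroman-4-one, via trilithio trianion 15 (not isolated), via ring-opened diketone 16 (not isolated)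
Conditions: 14 (2.5 equiv), LDA (3.05 equiv per 14), THF, −78 → 0 °C; then 10 (1 equiv), −78 → −10 °C; AcOH at −78 °C, then pH 4 buffer
Reagents that add atoms: none
Why: Claisen-type acylation of a polyanion, in which the least stabilised terminal CH2 carbanion of 15 attacks the non-enolisable acylal carbonyl of 10, collapse expels acetone and the C8a phenoxide, and after the mild acid quench the phenol adds to the new ketone (6-exo-trig) to give the racemic hemiketal.

**Step 7**
Reactants: 17 rac-7-(tert-butyldimethylsilyloxy)-2-hydroxy-2-[(4-hydroxy-2-oxo-2H-pyran-6-yl)methyl]-5-(3-methylbutyl)chroman-4-one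
Product: 18 rac-2,7-dihydroxy-2-[(4-hydroxy-2-oxo-2H-pyran-6-yl)methyl]-5-(3-methylbutyl)chroman-4-one
Conditions: Et3N·3HF, THF, 0 °C → rt; pH 4 buffer/EtOAc
Reagents that add atoms: none
Why: Fluoride-mediated cleavage of the aryl silyl ether under nearly neutral conditions, which should spare the acid- and heat-sensitive hemiketal and the pyrone.

**Step 8**
Reactants: 18 rac-2,7-dihydroxy-2-[(4-hydroxy-2-oxo-2H-pyran-6-yl)methyl]-5-(3-methylbutyl)chroman-4-one; 19 N,N-dimethyl-1-phenylethylamine of the appropriate hand for the (2R)-hemiketal
Product: 21 N,N-dimethyl-1-phenylethylammonium salt of the (2R)-hemiketal (pyron-4-olate), via ring-opened diketone 20 (not isolated)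
Conditions: 19 (1.05 equiv), i-PrOAc–MeCN, seeded slurry, temperature cycling 35 ⇄ 15 °C, several days; filter at 0 °C
Reagents that add atoms: none
Why: Proposed new method: in solution the amine/pyronate pair catalyses reversible cleavage of the O1–C2 bond to the achiral ring-opened diketone 20, so both C2 epimers of the salt interconvert while only the less soluble diastereomeric salt 21 leaves the equilibrium as a solid, and the whole mass should be funnelled into one configuration (crystallisation-induced diastereomer transformation). The closest known reaction types are the crystallisation of a single anomer from a mutarotating sugar and the amine-salt transformation of carboxylic acids with a labile stereocentre, but neither has been shown on 2-hydroxychroman-4-ones. The pyranone ring is closed, and closed again after each opening, by 6-exo-trig addition of the C8a phenol oxygen to the C2 ketone. The configuration at C2 is controlled by the lattice energy of the (2R)-acid·amine salt and not by any kinetic facial bias. The step needs a clear solubility gap between the two salts and an epimerisation that is faster than dehydration: the 4-hydroxy-2-pyrone (pKa about 5) one CH2 away from C2 places the chiral cation next to the stereocentre, the peri 5-isopentyl group favours the closed hemiketal over the diketone, and a tertiary amine cannot condense with the diketone or the pyrone.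

**Step 9**
Reactants: 21 N,N-dimethyl-1-phenylethylammonium salt of the (2R)-hemiketal
Product: 22 (2R)-2,7-dihydroxy-2-[(4-hydroxy-2-oxo-2H-pyran-6-yl)methyl]-5-(3-methylbutyl)-2,3-dihydro-4H-chromen-4-one
Conditions: 1 M HCl (1.0 equiv), EtOAc, 0 °C, minutes; dry and concentrate cold; precipitate with heptane; store as a solid at −20 °C
Reagents that add atoms: none
Why: Salt break by acid–base extraction, in which proton transfer to the pyronate is instantaneous and carries the amine (the catalyst of ring opening) into the water layer, so C2 should keep its configuration, while cold and brief handling avoids acid-catalysed dehydration.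

**Compound list**
1 | 2,2,6-trimethyl-4H-1,3-dioxin-4-one | CC1=CC(=O)OC(C)(C)O1 | starting material
2 | acetyl chloride | CC(=O)Cl | starting material
3 | lithium dienolate of 1 | [Li+].C=C1C=C([O-])OC(C)(C)O1 | intermediate
4 | 2,2-dimethyl-6-(2-oxopropyl)-4H-1,3-dioxin-4-one | CC(=O)CC1=CC(=O)OC(C)(C)O1 | intermediate
5 | 4-methylpentanoyl chloride | CC(C)CCC(=O)Cl | starting material
6 | N-methoxy-N,4-dimethylpentanamide | CC(C)CCC(=O)N(C)OC | intermediate
7 | dilithio dianion of 4 | [Li+].[Li+].C=C([O-])C=C1C=C([O-])OC(C)(C)O1 | intermediate
8 | 2,2-dimethyl-6-(7-methyl-2,4-dioxooctyl)-4H-1,3-dioxin-4-one | CC(C)CCC(=O)CC(=O)CC1=CC(=O)OC(C)(C)O1 | intermediate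
9 | 7-hydroxy-2,2-dimethyl-5-(3-methylbutyl)-4H-1,3-benzodioxin-4-one | CC(C)CCc1cc(O)cc2OC(C)(C)OC(=O)c12 | intermediate
10 | 7-(tert-butyldimethylsilyloxy)-2,2-dimethyl-5-(3-methylbutyl)-4H-1,3-benzodioxin-4-one | CC(C)CCc1cc(O[Si](C)(C)C(C)(C)C)cc2OC(C)(C)OC(=O)c12 | intermediate
11 | 4-hydroxy-6-methyl-2H-pyran-2-one | Cc1cc(O)cc(=O)o1 | starting material
12 | N-methoxy-N-methylacetamide | CC(=O)N(C)OC | starting material
13 | dilithio dianion of 11 | [Li+].[Li+].C=C1C=C([O-])C=C([O-])O1 | intermediate
14 | 4-hydroxy-6-(2-oxopropyl)-2H-pyran-2-one | CC(=O)Cc1cc(O)cc(=O)o1 | intermediate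
15 | trilithio trianion of 14 | [Li+].[Li+].[Li+].C=C([O-])C=C1C=C([O-])C=C([O-])O1 | intermediate
16 | 6-{4-[4-(tert-butyldimethylsilyloxy)-2-hydroxy-6-(3-methylbutyl)phenyl]-2,4-dioxobutyl}-4-hydroxy-2H-pyran-2-one (achiral) | CC(C)CCc1cc(O[Si](C)(C)C(C)(C)C)cc(O)c1C(=O)CC(=O)Cc1cc(O)cc(=O)o1 | intermediate
17 | rac-7-(tert-butyldimethylsilyloxy)-2-hydroxy-2-[(4-hydroxy-2-oxo-2H-pyran-6-yl)methyl]-5-(3-methylbutyl)chroman-4-one (racemic) | CC(C)CCc1cc(O[Si](C)(C)C(C)(C)C)cc2OC(O)(Cc3cc(O)cc(=O)o3)CC(=O)c12 | intermediate
18 | rac-2,7-dihydroxy-2-[(4-hydroxy-2-oxo-2H-pyran-6-yl)methyl]-5-(3-methylbutyl)chroman-4-one (racemic) | CC(C)CCc1cc(O)cc2OC(O)(Cc3cc(O)cc(=O)o3)CC(=O)c12 | intermediate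
19 | N,N-dimethyl-1-phenylethylamine (one enantiomer, written and drawn without its configuration here and in 21) | CC(N(C)C)c1ccccc1 | starting material
20 | 6-{4-[2,4-dihydroxy-6-(3-methylbutyl)phenyl]-2,4-dioxobutyl}-4-hydroxy-2H-pyran-2-one (achiral) | CC(C)CCc1cc(O)cc(O)c1C(=O)CC(=O)Cc1cc(O)cc(=O)o1 | intermediate
21 | N,N-dimethyl-1-phenylethylammonium (2R)-pyron-4-olate salt | CC(C)CCc1cc(O)cc2c1C(=O)C[C@@](O)(Cc1cc([O-])cc(=O)o1)O2.CC([NH+](C)C)c1ccccc1 | intermediate
22 | (2R)-2,7-dihydroxy-2-[(4-hydroxy-2-oxo-2H-pyran-6-yl)methyl]-5-(3-methylbutyl)-2,3-dihydro-4H-chromen-4-one | CC(C)CCc1cc(O)cc2c1C(=O)C[C@@](O)(Cc1cc(O)cc(=O)o1)O2 | target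

**Total step count:** 9
**Longest linear sequence:** 7 (steps 1, 3, 4, 6, 7, 8, 9)

**Steps most likely to fail**

1. **Step 8 (Proposed new method).** The two diastereomeric salts may co-crystallise or separate as an oil. Ring-chain epimerisation may also be slower than base-induced dehydration of the hemiketal during the long slurry ageing.
   Fallback with known chemistry: it sets out from 18 and replaces the dynamic salt crystallisation by preparative enantioselective chromatography (SFC on an immobilised polysaccharide phase, CO2/i-PrOH with a trace of formic acid, column at or below 10 °C). This separates 22 from the (2S)-enantiomer F1. F1 is re-equilibrated to 18 with catalytic Et3N in EtOAc and recycled. The fallback comes back to the route at 22, so steps 8 and 9 are skipped.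

2. **Step 6.** The third deprotonation may be incomplete, or proton transfer from the liberated acetone may quench the terminal carbanion. Attack at a carbonyl flanked by the isopentyl group may be slow, and the silyl ether may be lost early.
   Fallback: it sets out from 10 and exchanges the ester acylation for an aldol addition followed by oxidation. DIBAL-H (CH2Cl2, −78 °C) reduces the acylal to 4-(tert-butyldimethylsilyloxy)-2-hydroxy-6-(3-methylbutyl)benzaldehyde F2. Trianion 15, with one extra equivalent for the phenol, adds to the more electrophilic and less hindered formyl group to give the β-hydroxy ketone F3. Oxidation of the benzylic carbinol (MnO2, or Dess–Martin periodinane/NaHCO3) gives diketone 16, which closes. The fallback comes back to the route at 17.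

3. **Step 3.** Proton exchange between the dianion and the amide is possible. The diketo-dioxinone may also cyclise early and unselectively during work-up and isolation.
   Fallback: it sets out from 11 and 6 and builds the benzene ring by a pyrone-to-benzene ring transformation. Dianion 13 is acylated with 6 to give 4-hydroxy-6-(5-methyl-2-oxohexyl)-2H-pyran-2-one F4. Aqueous KOH opens the lactone to the triketo acid, which closes by aldol condensation to 2,4-dihydroxy-6-(3-methylbutyl)benzoic acid F5. TFAA/TFA/acetone forms the acetonide. The fallback comes back to the route at 9, which is silylated as in the second half of step 4.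

**Further compounds**
F1 | step 8 | (2S)-2,7-dihydroxy-2-[(4-hydroxy-2-oxo-2H-pyran-6-yl)methyl]-5-(3-methylbutyl)-2,3-dihydro-4H-chromen-4-one | CC(C)CCc1cc(O)cc2c1C(=O)C[C@](O)(Cc1cc(O)cc(=O)o1)O2
F2 | step 6 | 4-(tert-butyldimethylsilyloxy)-2-hydroxy-6-(3-methylbutyl)benzaldehyde | CC(C)CCc1cc(O[Si](C)(C)C(C)(C)C)cc(O)c1C=O
F3 | step 6 | rac-6-{4-[4-(tert-butyldimethylsilyloxy)-2-hydroxy-6-(3-methylbutyl)phenyl]-4-hydroxy-2-oxobutyl}-4-hydroxy-2H-pyran-2-one | CC(C)CCc1cc(O[Si](C)(C)C(C)(C)C)cc(O)c1C(O)CC(=O)Cc1cc(O)cc(=O)o1
F4 | step 3 | 4-hydroxy-6-(5-methyl-2-oxohexyl)-2H-pyran-2-one | CC(C)CCC(=O)Cc1cc(O)cc(=O)o1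
F5 | step 3 | 2,4-dihydroxy-6-(3-methylbutyl)benzoic acid | CC(C)CCc1cc(O)cc(O)c1C(=O)O
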